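**Retrosynthetic overview**

1. Target ⇒ its hexa-O-benzyl ether; global hydrogenolysis is the last step.
2. Key disconnection: the C2–O1 bond of the flavanone ⇒ a 2'-hydroxychalcone. A catalytic enantioselective 6-endo oxa-Michael addition closes the last ring and sets C2 as (S).
3. Chalcone Cα=Cβ ⇒ biaryl aldehyde + 2'-hydroxy-4',6'-bis(benzyloxy)acetophenone (Claisen–Schmidt condensation).
4. Biaryl bond C3'–C8'' ⇒ 8-iodo-tri-O-benzylapigenin + 4-(benzyloxy)-3-bromobenzaldehyde (one-pot borylation/Suzuki–Miyaura coupling).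
5. Ring order: the three flavone rings come intact from apigenin; flavanone rings A and B come from the acetophenone and the aldehyde; flavanone ring C (the dihydropyranone) is formed last.

**Assumptions**

- The target is (2S)-2,3-dihydroamentoflavone. The C3'–C8'' biaryl axis has no descriptor in the SMILES and is treated as freely rotating on the laboratory time scale.
- 4-(Benzyloxy)-3-bromobenzaldehyde and 2'-hydroxy-4',6'-bis(benzyloxy)acetophenone are taken as bought catalogue compounds (each is otherwise one benzylation away from 3-bromo-4-hydroxybenzaldehyde or 2',4',6'-trihydroxyacetophenone).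
- Catalyst for step 5 (organocatalyst, called BIMP-1, used preformed): 1-[3,5-bis(trifluoromethyl)phenyl]-3-[3,3-dimethyl-1-{[tris(4-methoxyphenyl)phosphoranylidene]amino}butan-2-yl]thiourea, from tert-leucine; one enantiomer, drawn without its configuration. SMILES: COc1ccc(cc1)P(=NCC(NC(=S)Nc1cc(cc(c1)C(F)(F)F)C(F)(F)F)C(C)(C)C)(c1ccc(OC)cc1)c1ccc(OC)cc1

**Route**

Step 1
Reactants: 1 apigenin
Product: 2 5,7-bis(benzyloxy)-2-[4-(benzyloxy)phenyl]-4H-chromen-4-one (tri-O-benzylapigenin)
Conditions: BnBr (4 equiv), K2CO3 (6 equiv), n-Bu4NI (cat.), DMF, 80 °C, 16 h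
Reagents that add atoms: benzyl bromide, BrCc1ccccc1
Why: Williamson ether synthesis, in which excess benzyl bromide and heating also alkylate the hydrogen-bonded 5-OH, so that all three phenols are masked by groups that come off later under neutral conditions.

Step 2
Reactants: 2 5,7-bis(benzyloxy)-2-[4-(benzyloxy)phenyl]-4H-chromen-4-one
Product: 3 5,7-bis(benzyloxy)-2-[4-(benzyloxy)phenyl]-8-iodo-4H-chromen-4-one
Conditions: NIS (1.05 equiv), TFA (0.2 equiv), CH2Cl2/MeCN, 0 °C to rt, dark
Reagents that add atoms: N-iodosuccinimide, O=C1CCC(=O)N1I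
Why: Electrophilic aromatic iodination, which in fully O-alkylated 5,7-dioxygenated flavones goes to C8 (para to the 5-benzyloxy group, ortho to the 7-benzyloxy group) because C6 is flanked by two benzyloxy groups and the other rings are far less electron-rich.

Step 3
Reactants: 4 4-(benzyloxy)-3-bromobenzaldehyde; 3 5,7-bis(benzyloxy)-2-[4-(benzyloxy)phenyl]-8-iodo-4H-chromen-4-one
Product: 6 4-(benzyloxy)-3-{5,7-bis(benzyloxy)-2-[4-(benzyloxy)phenyl]-4-oxo-4H-chromen-8-yl}benzaldehyde, via pinacol boronate 5 (not isolated)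
Conditions: (a) 4 (1.5 equiv), B2pin2 (1.6 equiv), PdCl2(dppf) (3 mol %), KOAc (4 equiv), 1,4-dioxane, 90 °C, 3 h; (b) 3 (1.0 equiv), Pd(OAc)2 (5 mol %), SPhos (10 mol %), aq. K3PO4 (3 M, 4 equiv), 90 °C, 12 h, same pot
Reagents that add atoms: bis(pinacolato)diboron, CC1(C)OB(OC1(C)C)B1OC(C)(C)C(C)(C)O1 (its boryl group is carried by 5 only)
Why: Miyaura borylation followed in the same pot by Suzuki–Miyaura coupling, in which SPhos-ligated zerovalent palladium is suited to the tri-ortho-substituted biaryl and the aldehyde, chromone and benzyl ethers are inert.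

Step 4
Reactants: 6 4-(benzyloxy)-3-{5,7-bis(benzyloxy)-2-[4-(benzyloxy)phenyl]-4-oxo-4H-chromen-8-yl}benzaldehyde; 7 1-[2,4-bis(benzyloxy)-6-hydroxyphenyl]ethan-1-one (2'-hydroxy-4',6'-bis(benzyloxy)acetophenone)
Product: 9 (2E)-1-[2,4-bis(benzyloxy)-6-hydroxyphenyl]-3-(4-(benzyloxy)-3-{5,7-bis(benzyloxy)-2-[4-(benzyloxy)phenyl]-4-oxo-4H-chromen-8-yl}phenyl)prop-2-en-1-one, via aldol adduct 8 (not isolated)
Conditions: 7 (1.1 equiv), KOH (50% aq., 15 equiv), EtOH/THF 1:1, rt, 36 h; then 1 M HCl to pH 5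
Reagents that add atoms: none
Why: Claisen–Schmidt condensation (aldol addition, then E1cB dehydration to the conjugated E-enone), in which the 2'-phenoxide stays open in strong base and the chromone tolerates aqueous KOH at room temperature.

Step 5
Reactants: 9 (2E)-1-[2,4-bis(benzyloxy)-6-hydroxyphenyl]-3-(4-(benzyloxy)-3-{5,7-bis(benzyloxy)-2-[4-(benzyloxy)phenyl]-4-oxo-4H-chromen-8-yl}phenyl)prop-2-en-1-one
Product: 10 (2S)-5,7-bis(benzyloxy)-2-(4-(benzyloxy)-3-{5,7-bis(benzyloxy)-2-[4-(benzyloxy)phenyl]-4-oxo-4H-chromen-8-yl}phenyl)chroman-4-one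
Conditions: BIMP-1 (10 mol %, the enantiomer that gives the 2S flavanone), toluene (0.05 M), −20 °C, about 48 h, stopped at 90–95% conversion with AcOH; ee by chiral HPLC, upgraded by recrystallisation if needed
Reagents that add atoms: none
Why: Proposed new method: the iminophosphorane of BIMP-1 is basic enough to deprotonate the chelated 2'-OH of 9 (breaking the OH···O=C hydrogen bond that makes amine bases sluggish and poorly selective here), the phenoxide stays ion-paired to the chiral aminophosphonium while the thiourea N–H pair binds the oxygen of the s-trans enone, so that 6-endo-trig attack of the phenoxide on the Si face of C-β forms the C2–O1 bond with (2S) configuration and the enolate is protonated at C3 by the phosphonium to release 10 and the free base; the 6'-benzyloxy group twists the chalcone and favours the closed form, the low temperature, non-polar solvent and acid quench keep the reverse E1cB ring opening (the racemisation path) much slower than ring closure, and the catalyst enantiomer, from L- or D-tert-leucine, is chosen for the required face; the closest known reaction types are the bifunctional iminophosphorane-catalysed intramolecular oxa-Michael addition of alcohols to unsaturated esters and amides and the cinchona thiourea-catalysed cyclisation of activated alkylidene beta-keto esters to flavanones, whereas a highly enantioselective cyclisation of an unactivated 2'-hydroxychalcone, here one carrying a flavone, has not been shown.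

Step 6
Reactants: 10 (2S)-5,7-bis(benzyloxy)-2-(4-(benzyloxy)-3-{5,7-bis(benzyloxy)-2-[4-(benzyloxy)phenyl]-4-oxo-4H-chromen-8-yl}phenyl)chroman-4-one
Product: 11 (2S)-2,3-dihydroamentoflavone (target, CNP0147846.1)
Conditions: H2 (1 atm), 10% Pd/C, THF/MeOH 1:1, rt, 4–8 h, stopped when debenzylation is complete
Reagents that add atoms: none
Why: Catalytic hydrogenolysis of the six benzyl aryl ethers under neutral conditions, where no base is present to open the flavanone by retro-oxa-Michael reaction (so C2 stays S) and the chromone C2=C3 bond and the aryl ketones are reduced far more slowly than O–benzyl bonds at 1 atm.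

**Compound list**

1 | apigenin | O=c1cc(-c2ccc(O)cc2)oc2cc(O)cc(O)c12 | starting material
2 | 5,7-bis(benzyloxy)-2-[4-(benzyloxy)phenyl]-4H-chromen-4-one | O=c1cc(-c2ccc(OCc3ccccc3)cc2)oc2cc(OCc3ccccc3)cc(OCc3ccccc3)c12 | intermediate
3 | 5,7-bis(benzyloxy)-2-[4-(benzyloxy)phenyl]-8-iodo-4H-chromen-4-one | O=c1cc(-c2ccc(OCc3ccccc3)cc2)oc2c(I)c(OCc3ccccc3)cc(OCc3ccccc3)c12 | intermediate
4 | 4-(benzyloxy)-3-bromobenzaldehyde | O=Cc1ccc(OCc2ccccc2)c(Br)c1 | starting material
5 | 4-(benzyloxy)-3-(4,4,5,5-tetramethyl-1,3,2-dioxaborolan-2-yl)benzaldehyde | O=Cc1ccc(OCc2ccccc2)c(B2OC(C)(C)C(C)(C)O2)c1 | intermediate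
6 | 4-(benzyloxy)-3-{5,7-bis(benzyloxy)-2-[4-(benzyloxy)phenyl]-4-oxo-4H-chromen-8-yl}benzaldehyde | O=Cc1ccc(OCc2ccccc2)c(-c2c(OCc3ccccc3)cc(OCc3ccccc3)c3c(=O)cc(-c4ccc(OCc5ccccc5)cc4)oc23)c1 | intermediate
7 | 1-[2,4-bis(benzyloxy)-6-hydroxyphenyl]ethan-1-one | CC(=O)c1c(O)cc(OCc2ccccc2)cc1OCc1ccccc1 | starting material
8 | rac-1-[2,4-bis(benzyloxy)-6-hydroxyphenyl]-3-hydroxy-3-(4-(benzyloxy)-3-{5,7-bis(benzyloxy)-2-[4-(benzyloxy)phenyl]-4-oxo-4H-chromen-8-yl}phenyl)propan-1-one | O=C(CC(O)c1ccc(OCc2ccccc2)c(-c2c(OCc3ccccc3)cc(OCc3ccccc3)c3c(=O)cc(-c4ccc(OCc5ccccc5)cc4)oc23)c1)c1c(O)cc(OCc2ccccc2)cc1OCc1ccccc1 | intermediate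
9 | (2E)-1-[2,4-bis(benzyloxy)-6-hydroxyphenyl]-3-(4-(benzyloxy)-3-{5,7-bis(benzyloxy)-2-[4-(benzyloxy)phenyl]-4-oxo-4H-chromen-8-yl}phenyl)prop-2-en-1-one | O=C(/C=C/c1ccc(OCc2ccccc2)c(-c2c(OCc3ccccc3)cc(OCc3ccccc3)c3c(=O)cc(-c4ccc(OCc5ccccc5)cc4)oc23)c1)c1c(O)cc(OCc2ccccc2)cc1OCc1ccccc1 | intermediate
10 | (2S)-5,7-bis(benzyloxy)-2-(4-(benzyloxy)-3-{5,7-bis(benzyloxy)-2-[4-(benzyloxy)phenyl]-4-oxo-4H-chromen-8-yl}phenyl)chroman-4-one | O=C1C[C@@H](c2ccc(OCc3ccccc3)c(-c3c(OCc4ccccc4)cc(OCc4ccccc4)c4c(=O)cc(-c5ccc(OCc6ccccc6)cc5)oc34)c2)Oc2cc(OCc3ccccc3)cc(OCc3ccccc3)c21 | intermediate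
11 | (2S)-2,3-dihydroamentoflavone | O=C1C[C@@H](c2ccc(O)c(-c3c(O)cc(O)c4c(=O)cc(-c5ccc(O)cc5)oc34)c2)Oc2cc(O)cc(O)c21 | target

**Step count and risks**

Total step count: 6. Longest linear sequence: 6 steps (1 → 2 → 3 → 6 → 9 → 10 → 11).

The three steps most likely to fail are steps 2, 3 and 5.

Step 2 (regiochemistry of iodination; C6 or over-iodination could compete). The fallback fixes the iodine position before the flavone is built. It sets out from acetophenone 7, which is iodinated ortho to the free phenol (NIS, MeCN, rt) to give 1-[4,6-bis(benzyloxy)-2-hydroxy-3-iodophenyl]ethan-1-one F1. Claisen–Schmidt condensation of this ketone with commercial 4-(benzyloxy)benzaldehyde (KOH, EtOH/THF, rt) gives (E)-1-[4,6-bis(benzyloxy)-2-hydroxy-3-iodophenyl]-3-[4-(benzyloxy)phenyl]prop-2-en-1-one F2. Oxidative cyclisation of that chalcone (I2 cat., DMSO, 120 °C) closes the chromone with the iodine necessarily at C8, and the sequence comes back to the route at 3.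

Step 3 (hindered tri-ortho biaryl coupling run in one pot; protodeboronation of 5 or deiodination of 3 could dominate). The fallback reverses the polarity of the coupling. It sets out from 3, which is borylated (B2pin2, PdCl2(dppf), KOAc, DMSO, 80 °C) and isolated as 5,7-bis(benzyloxy)-2-[4-(benzyloxy)phenyl]-8-(4,4,5,5-tetramethyl-1,3,2-dioxaborolan-2-yl)-4H-chromen-4-one F3. This electron-rich, di-ortho-alkoxy boronate is then coupled with the electron-poor bromide 4 (Pd(OAc)2, SPhos, K3PO4, toluene/water, 90 °C), a pairing in which oxidative addition is fast and the ligand is known to handle 2,6-dioxygenated boron partners. The fallback comes back to the route at 6.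

Step 5 (the proposed new enantioselective cyclisation; low rate with the electron-rich ring B, low ee, or erosion by reversibility). The fallback uses only known chemistry. It sets out from 9, which is cyclised without stereocontrol (NaOAc, EtOH/THF, reflux) to racemic 5,7-bis(benzyloxy)-2-(4-(benzyloxy)-3-{5,7-bis(benzyloxy)-2-[4-(benzyloxy)phenyl]-4-oxo-4H-chromen-8-yl}phenyl)chroman-4-one F4. The racemate is resolved by preparative chiral chromatography on an amylose tris(3,5-dimethylphenylcarbamate) phase; the (2S) enantiomer is 10, where the fallback comes back to the route. The separated (2R)-5,7-bis(benzyloxy)-2-(4-(benzyloxy)-3-{5,7-bis(benzyloxy)-2-[4-(benzyloxy)phenyl]-4-oxo-4H-chromen-8-yl}phenyl)chroman-4-one F5 is re-equilibrated with NaOAc through the chalcone and recycled. The absolute configuration is confirmed on 11 by its circular dichroism spectrum against (2S)-naringenin.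

**Further compounds**

F1 | step 2 | 1-[4,6-bis(benzyloxy)-2-hydroxy-3-iodophenyl]ethan-1-one | CC(=O)c1c(O)c(I)c(OCc2ccccc2)cc1OCc1ccccc1
F2 | step 2 | (E)-1-[4,6-bis(benzyloxy)-2-hydroxy-3-iodophenyl]-3-[4-(benzyloxy)phenyl]prop-2-en-1-one | O=C(/C=C/c1ccc(OCc2ccccc2)cc1)c1c(O)c(I)c(OCc2ccccc2)cc1OCc1ccccc1
F3 | step 3 | 5,7-bis(benzyloxy)-2-[4-(benzyloxy)phenyl]-8-(4,4,5,5-tetramethyl-1,3,2-dioxaborolan-2-yl)-4H-chromen-4-one | O=c1cc(-c2ccc(OCc3ccccc3)cc2)oc2c(B3OC(C)(C)C(C)(C)O3)c(OCc3ccccc3)cc(OCc3ccccc3)c12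
F4 | step 5 | rac-5,7-bis(benzyloxy)-2-(4-(benzyloxy)-3-{5,7-bis(benzyloxy)-2-[4-(benzyloxy)phenyl]-4-oxo-4H-chromen-8-yl}phenyl)chroman-4-one | O=C1CC(c2ccc(OCc3ccccc3)c(-c3c(OCc4ccccc4)cc(OCc4ccccc4)c4c(=O)cc(-c5ccc(OCc6ccccc6)cc5)oc34)c2)Oc2cc(OCc3ccccc3)cc(OCc3ccccc3)c21
F5 | step 5 | (2R)-5,7-bis(benzyloxy)-2-(4-(benzyloxy)-3-{5,7-bis(benzyloxy)-2-[4-(benzyloxy)phenyl]-4-oxo-4H-chromen-8-yl}phenyl)chroman-4-one | O=C1C[C@H](c2ccc(OCc3ccccc3)c(-c3c(OCc4ccccc4)cc(OCc4ccccc4)c4c(=O)cc(-c5ccc(OCc6ccccc6)cc5)oc34)c2)Oc2cc(OCc3ccccc3)cc(OCc3ccccc3)c21
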